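A ratio was where I began on your quick question and your hunch that more substrate must give the better percentage: the pace at which by-product multiplies over the pace at which protic impurity is quenched.

    partner + protic impurity → quenched reagent (k1 = 0.78 L mol⁻¹ min⁻¹)
    substrate + partner + by-product → product + 2 by-product (k2 = 37 L² mol⁻² min⁻¹)
    substrate + partner → product + by-product (k3 = 3.1 × 10⁻⁴ L mol⁻¹ min⁻¹)

| flask | substrate | partner | protic impurity | time |
|---|---|---|---|---|
| north | 6.0 mM | 24.0 mM | 6.00 mM | 10 h |
| west | 20 mM | 24.0 mM | 6.00 mM | 10 h |
| south | 60 mM | 24.0 mM | 6.00 mM | 10 h |
| south-west | 200 mM | 24.0 mM | 6.00 mM | 10 h |

- "hardly changes" means that all values lie within two and a half points (for a concentration: within two and a half percent of the largest)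
- run time (north): 10 h

1. amount of product at the end, in percent of the substrate charged for north, west, south, south-west, in this order
2. how that number moves from the first to the last of them (falls, then rises / rises, then falls / rises all the way / hardly changes / falls all the way)

The quench and both product steps run in proportion to partner, so I let partner cancel and counted time in partner-exposure. On that clock, protic impurity fell with the quench constant, while by-product multiplied with the constant of the autocatalytic step times the substrate. In south, their ratio is 2.85. The background step seeds by-product at 0.00838 mM. I put ignition, the end of the induction period of this autocatalysis, where by-product nears the partner charge, 7.96 multiplications by e later. That gave 6.10% in south: the spared share, the part of the protic impurity still unquenched at ignition, which is e to the minus multiplications over ratio.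

South holds 60 mM of substrate against 24.0 mM of partner, which makes partner the limiting reagent. I put ignition at 3.32 h, earlier than the 10 h allowed. So I took one partner for each quenched reagent and gave the rest of the partner charge to product, which came to 18.4 mM, or 30.7% of the substrate. For north, ignition at 33.2 h lay later than the time allowed. For west, 9.96 h sat on it, so I stopped there.

The forecast said 1.5%, 41.7%, 30.6% and 10.3%, so rises, then falls, holding that “Product then follows a logistic curve”. Its south figure stands close to my 30.7%, but on the same clock, so the nearness is no check.

The runs gave 1.50%, 41.7%, 30.6% and 10.3%, so rises, then falls, and that row belongs to the time allowed: north reached >99.9% after 100 h, while south-west did not move. South kept 5.9% of its protic impurity, beside a spared share of 6.10%. In south-west the ratio of the two paces is 9.49, larger than in south, which makes the spared share 43.2%, and that flask ended with 43% of its protic impurity unquenched.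

All constants belong to no real substance; the result is computed.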